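**Remarks.** Ring locants used throughout: C1 = quaternary carbon (methyl, vinyl), C2 = ring CH2, C3 = acyloxy carbon, C4 = carbon bearing the acrylic acid, C5 = carbinol carbon, C6 = carbon bearing the 3-hydroxyprop-1-en-2-yl group. The target is assumed to be isolable as the free γ-hydroxy acid as long as the pH stays above about 4; stronger acid would close the γ-lactone onto the cis O5 and is avoided once O5 is free.

## Retrosynthetic overview

1. Target 31 ← global fluoride deprotection of 30 ← esterification of C3–OH with (S)-acid 28. The acrylic acid comes from a C4 malonate (Mannich methylenation); C4 and C5 come from two hydride additions to alkylidene malonate 18, both on the face opposite to the C1 methyl, O3 and the C6 side chain.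
2. Key disconnection: cyclohexanone 15 ← eight-membered 2-alkylidene-oxocene 14 by Claisen ring contraction. Enabling feature: with C5 as ketone, C5(=O)–C6–C1–CH=CH2 is a γ,δ-unsaturated ketone; tying the vinyl CH2 to the C5 oxygen gives the ring O–C5–C4–C3–C2–C1=CH–CH2, with C6 as the exocyclic enol ether carbon.
3. 14 ← Tebbe methylenation, ring-closing metathesis and oxa-Michael addition of allyl alcohol to ynone 10; 10 ← (R)-epichlorohydrin (supplies C3), isopropenyl Grignard reagent, acetylide and a silyloxyacetaldehyde.
4. Ring order: oxocene first (metathesis), then the cyclohexane by contraction of that ring. The one bought stereocentre (C3) relays C1 and C6 in the key step, then C4 and C5.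

Key step: step 9

## Route

Step 1
Reactants: 1 (R)-epichlorohydrin; 2 isopropenylmagnesium bromide
Product: 3 (R)-1-chloro-4-methylpent-4-en-2-ol
Conditions: CuI (10 mol%), THF, −40 to −20 °C; aq NH4Cl
Reagents that add atoms: none
Why: Copper-catalysed Grignard opening of the epoxide at its unsubstituted carbon (SN2) is faster than attack at the C–Cl bond and touches no bond of the stereocentre, so the C3 configuration of the target is bought with 1.

Step 2
Reactants: 3 (R)-1-chloro-4-methylpent-4-en-2-ol; 4 lithium acetylide ethylenediamine complex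
Product: 6 (R)-2-methylhept-1-en-6-yn-4-ol, via epoxide 5 (not isolated)
Conditions: 4 (3 equiv), DMSO, 0 °C to rt; aq NH4Cl
Reagents that add atoms: none
Why: The acetylide first closes the chlorohydrin to epoxide 5 (intramolecular Williamson reaction) and a second equivalent opens it at the terminal carbon (SN2 epoxide alkynylation), again without touching the stereocentre.

Step 3
Reactants: 6 (R)-2-methylhept-1-en-6-yn-4-ol
Product: 7 (R)-4-(4-methoxybenzyloxy)-2-methylhept-1-en-6-yne
Conditions: NaH, 4-methoxybenzyl chloride, Bu4NI (cat.), THF–DMF, 0 °C to rt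
Reagents that add atoms: 4-methoxybenzyl chloride, COc1ccc(CCl)cc1
Why: Williamson etherification of the secondary alkoxide; the PMB ether survives the bases, hydrides and heat that follow and is later removed oxidatively in the presence of silyl ethers.

Step 4
Reactants: 7 (R)-4-(4-methoxybenzyloxy)-2-methylhept-1-en-6-yne; 8 2-(tert-butyldimethylsilyloxy)acetaldehyde
Product: 9 (6R)-1-(tert-butyldimethylsilyloxy)-6-(4-methoxybenzyloxy)-8-methylnon-8-en-3-yn-2-ol (both C2 epimers)
Conditions: n-BuLi, THF, −78 °C; then 8, −78 °C; aq NH4Cl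
Reagents that add atoms: none
Why: 1,2-Addition of the lithium acetylide to the aldehyde; the new carbinol centre forms as a mixture, which is harmless because it is oxidised in step 5.

Step 5
Reactants: 9 propargylic alcohol
Product: 10 (R)-1-(tert-butyldimethylsilyloxy)-6-(4-methoxybenzyloxy)-8-methylnon-8-en-3-yn-2-one
Conditions: activated MnO2 (excess), CH2Cl2, rt
Reagents that add atoms: none
Why: Chemoselective MnO2 oxidation of the propargylic alcohol gives the conjugated ynone needed as Michael acceptor.

Step 6
Reactants: 10 ynone; 11 allyl alcohol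
Product: 12 (R,E)-4-(allyloxy)-1-(tert-butyldimethylsilyloxy)-6-(4-methoxybenzyloxy)-8-methylnona-3,8-dien-2-one
Conditions: PMe3 (10 mol%), 11 (3 equiv), CH2Cl2, 0 °C to rt
Reagents that add atoms: none
Why: Phosphine-catalysed conjugate addition (oxa-Michael) of the alcohol to the ynone places oxygen on the β-carbon (future C5) and gives the thermodynamically preferred E vinylogous ester, in which the acyl group is trans to oxygen and cis to the C4 methylene, the geometry that step 9 translates into the C6 configuration.

Step 7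
Reactants: 12 acyclic allyl vinylogous ester
Product: 13 (E)-1-(tert-butyldimethylsilyloxy)-3-[(4R,6Z)-4-(4-methoxybenzyloxy)-6-methyl-3,4,5,8-tetrahydro-2H-oxocin-2-ylidene]propan-2-one
Conditions: second-generation Grubbs catalyst RuCl2(=CHPh)(H2IMes)(PCy3) (10 mol%), toluene (1 mM), 80 °C
Reagents that add atoms: none
Why: Ring-closing metathesis of the allyl ether with the 1,1-disubstituted olefin, a reaction type with precedent for eight-membered cyclic ethers and for trisubstituted cyclooctenes; the ring size enforces the Z olefin, and the sp2 enol ether carbon plus high dilution favour closure over oligomerisation.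

Step 8
Reactants: 13 eight-membered vinylogous ester
Product: 14 (2E,4R,6Z)-2-[2-(tert-butyldimethylsilyloxymethyl)prop-2-en-1-ylidene]-4-(4-methoxybenzyloxy)-6-methyl-3,4,5,8-tetrahydro-2H-oxocine
Conditions: Tebbe reagent Cp2Ti(CH2)(Cl)AlMe2 (1.5 equiv), pyridine (cat.), THF–toluene, −40 to 0 °C; aq NaOH; basic alumina
Reagents that add atoms: Tebbe reagent, C[Al-]1(C)C[Ti]([Cl+]1)(C1C=CC=C1)C1C=CC=C1
Why: Tebbe methylenation converts the vinylogous ester carbonyl into the 1,1-disubstituted olefin of the future C6 side chain under non-basic conditions, so neither the enol ether geometry nor the C3 centre is disturbed.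

Step 9
Reactants: 14 2-alkylidene-oxocene (dienyl allyl ether)
Product: 15 (2R,3S,5R)-2-[3-(tert-butyldimethylsilyloxy)prop-1-en-2-yl]-5-(4-methoxybenzyloxy)-3-methyl-3-vinylcyclohexan-1-one
Conditions: xylenes (5 mM), 150 °C, sealed base-washed vessel, BHT (cat.)
Reagents that add atoms: none
Why: Thermal [3,3]-sigmatropic (Claisen) rearrangement of the allyl vinyl ether embedded in the oxocene: the exocyclic enol ether carbon (C6) bonds to the methyl-bearing ring olefin carbon (C1) while the O–CH2 bond breaks, so the eight-membered ring O–C5–C4–C3–C2–C1=CH–CH2 contracts to the six-membered ring C1–C6 and releases C5 as ketone and CH=CH2 as the vinyl group. The closest known reaction types are the Claisen ring expansion of lactone-derived 2-methylene-6-vinyltetrahydropyrans to cyclooctenones and the ketene acetal Claisen ring contraction of unsaturated macrolactones. The cyclohexanone closes by transannular six-membered C–C bond formation (contraction by two atoms) through an all-chair bicyclo[3.3.1]nonane-like array in which the pericyclic ring and the new carbocycle share C5, C6 and C1. C1 is controlled by C3: its OPMB group must sit exo (equatorial on the forming chair) because the endo position points at the migrating CH2, so the O–CH2–CH bridge and hence the vinyl group end up trans to OPMB and the methyl cis. C6 is controlled by the E enol ether (side chain equatorial on the pericyclic chair, axial on the new ring, anti to the vinyl group) together with the ring-enforced Z olefin. The step needs chair over boat and [3,3] shift over [1,5]-hydrogen shift or hydrolysis of the dienyl ether; the fit of the E,Z substrate to the all-chair array, the strain released from the medium ring and neutral base-washed conditions secure this.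

Step 10
Reactants: 15 cyclohexanone; 16 diethyl 2-oxomalonate
Product: 17 diethyl 2-hydroxy-2-[(3R,4S,6R)-3-[3-(tert-butyldimethylsilyloxy)prop-1-en-2-yl]-6-(4-methoxybenzyloxy)-4-methyl-2-oxo-4-vinylcyclohexyl]malonate (both epimers at ring C4)
Conditions: LiN(iPr)2 (1.1 equiv), THF, −78 °C; then 16, −78 °C; AcOH quench at −78 °C
Reagents that add atoms: none
Why: Kinetic deprotonation takes place at the unhindered C4 methylene rather than at the C6 methine next to the quaternary centre, and the lithium enolate adds (aldol addition) to the very electrophilic central carbonyl of 16; the C4 configuration is irrelevant because it is erased in step 11.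

Step 11
Reactants: 17 aldol adduct
Product: 18 diethyl 2-[(3R,4S,6R)-3-[3-(tert-butyldimethylsilyloxy)prop-1-en-2-yl]-6-(4-methoxybenzyloxy)-4-methyl-2-oxo-4-vinylcyclohexylidene]malonate
Conditions: SOCl2, pyridine, CH2Cl2, 0 °C
Reagents that add atoms: none
Why: Activation of the tertiary alcohol as chlorosulfite and E1cB-type loss toward the only β-hydrogen, the acidic C4–H, completes the aldol condensation to the alkylidene malonate.

Step 12
Reactants: 18 alkylidene malonate
Product: 20 diethyl 2-[(1S,2S,3R,4S,6R)-3-[3-(tert-butyldimethylsilyloxy)prop-1-en-2-yl]-2-hydroxy-6-(4-methoxybenzyloxy)-4-methyl-4-vinylcyclohexyl]malonate, via keto malonate 19 (not isolated)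
Conditions: NaBH4 (4 equiv), EtOH–THF, −40 to −10 °C; AcOH quench at −40 °C
Reagents that add atoms: none
Why: Conjugate hydride reduction of the alkylidene malonate is followed in the same pot by ketone reduction; allylic 1,3-strain with the alkylidene ester holds the C3–OPMB group axial and syn to the axial C1 methyl, so hydride adds to C4 and then (equatorial attack) to C5 from the opposite face, which sets C4 and C5 with malonyl and hydroxyl cis to O3 and to the C6 side chain, while the malonate stays as its enolate and cannot lactonise.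

Step 13
Reactants: 20 hydroxy malonate
Product: 21 O5-triethylsilyl ether of 20
Conditions: TESOTf, 2,6-lutidine, CH2Cl2, −78 to 0 °C
Reagents that add atoms: triethylsilyl trifluoromethanesulfonate, CC[Si](CC)(CC)OS(=O)(=O)C(F)(F)F
Why: Silylation with the silyl triflate, which is reactive enough for the hindered axial C5 hydroxyl, blocks lactone formation in the steps that follow.

Step 14
Reactants: 21 silyl ether malonate
Product: 23 2-substituted acrylic acid (C4 side chain C(=CH2)CO2H; O5-TES, O3-PMB, primary O-TBS; ring configuration as in 31), via malonic acid 22 (not isolated)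
Conditions: LiOH·H2O (6 equiv), THF–MeOH–H2O, 40 °C; 1 M HCl to pH 4 at 0 °C, extract; then aq CH2O (37%), Et2NH, EtOAc, 60 °C
Reagents that add atoms: lithium hydroxide, [Li+].[OH-]; formaldehyde, C=O
Why: Saponification to malonic acid 22 and Mannich-type decarboxylative methylenation with formaldehyde and a secondary amine, the classical route from monosubstituted malonic acids to 2-substituted acrylic acids; no stereocentre is touched.

Step 15
Reactants: 23 acrylic acid
Product: 24 2-(trimethylsilyl)ethyl ester of 23
Conditions: 2-(trimethylsilyl)ethanol, EDCI·HCl, DMAP, CH2Cl2, rt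
Reagents that add atoms: 2-(trimethylsilyl)ethanol, C[Si](C)(C)CCO
Why: Carbodiimide (Steglich) esterification masks the acid as a fluoride-labile ester so that it cannot lactonise onto O3 or interfere in step 19.

Step 16
Reactants: 24 PMB ether
Product: 25 C3 alcohol (O5-TES, primary O-TBS, 2-(trimethylsilyl)ethyl acrylate; ring configuration as in 31)
Conditions: DDQ, CH2Cl2–pH 7 buffer, 0 °C
Reagents that add atoms: none
Why: Oxidative cleavage of the PMB ether with DDQ frees the C3 hydroxyl without touching the silyl ethers, the ester or the olefins.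

Step 17
Reactants: 26 methyl (S)-3-hydroxy-2-methylpropanoate
Product: 27 methyl (S)-3-(tert-butyldimethylsilyloxy)-2-methylpropanoate
Conditions: TBSCl, imidazole, DMF, rt
Reagents that add atoms: tert-butyldimethylsilyl chloride, CC(C)(C)[Si](C)(C)Cl
Why: Standard silylation of the primary alcohol, which leaves the stereocentre untouched.

Step 18
Reactants: 27 silyloxy ester
Product: 28 (S)-3-(tert-butyldimethylsilyloxy)-2-methylpropanoic acid
Conditions: LiOH, THF–H2O, 0 °C to rt; 1 M HCl to pH 4 at 0 °C
Reagents that add atoms: lithium hydroxide, [Li+].[OH-]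
Why: Saponification at low temperature, which does not epimerise the α-centre of this β-silyloxy ester.

Step 19
Reactants: 25 C3 alcohol; 28 (S)-acid
Product: 30 fully protected ester (O3 acylated by 28; O5-TES; two primary O-TBS; 2-(trimethylsilyl)ethyl acrylate), via mixed anhydride 29 (not isolated)
Conditions: 28, 2,4,6-trichlorobenzoyl chloride, Et3N, THF, rt; then 25, DMAP, toluene, rt to 40 °C
Reagents that add atoms: none
Why: Yamaguchi esterification through mixed anhydride 29; the C3 hydroxyl is the only free alcohol, and acyl transfer through the acylpyridinium avoids a ketene, so the (S) centre of the acid is kept.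

Step 20
Reactants: 30 fully protected ester
Product: 31 2-[(1S,2S,3R,4S,6R)-4-ethenyl-2-hydroxy-6-[(2S)-3-hydroxy-2-methylpropanoyl]oxy-3-(3-hydroxyprop-1-en-2-yl)-4-methylcyclohexyl]prop-2-enoic acid
Conditions: TBAF (8 equiv), AcOH (6 equiv), THF, 0 °C to rt; pH 6 phosphate buffer work-up, cold extraction
Reagents that add atoms: none
Why: Buffered fluoride cleaves the three silyl ethers and fragments the 2-(trimethylsilyl)ethyl ester (β-elimination) in one operation; the acetic acid buffer suppresses acyl migration from O3 to O5 and the product is released as carboxylate, so the γ-lactone should not close.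

## Compound list

1 | (R)-epichlorohydrin | ClC[C@H]1CO1 | starting material
2 | isopropenylmagnesium bromide | CC(=C)[Mg]Br | starting material
3 | (R)-1-chloro-4-methylpent-4-en-2-ol | C=C(C)C[C@@H](O)CCl | intermediate
4 | lithium acetylide ethylenediamine complex | [Li]C#C.NCCN | starting material
5 | (R)-2-(2-methylprop-2-en-1-yl)oxirane | C=C(C)C[C@@H]1CO1 | intermediate
6 | (R)-2-methylhept-1-en-6-yn-4-ol | C=C(C)C[C@@H](O)CC#C | intermediate
7 | (R)-4-(4-methoxybenzyloxy)-2-methylhept-1-en-6-yne | C=C(C)C[C@@H](OCc1ccc(OC)cc1)CC#C | intermediate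
8 | 2-(tert-butyldimethylsilyloxy)acetaldehyde | O=CCO[Si](C)(C)C(C)(C)C | starting material
9 | (6R)-1-(tert-butyldimethylsilyloxy)-6-(4-methoxybenzyloxy)-8-methylnon-8-en-3-yn-2-ol (C2 epimers) | C=C(C)C[C@@H](OCc1ccc(OC)cc1)CC#CC(O)CO[Si](C)(C)C(C)(C)C | intermediate
10 | (R)-1-(tert-butyldimethylsilyloxy)-6-(4-methoxybenzyloxy)-8-methylnon-8-en-3-yn-2-one | C=C(C)C[C@@H](OCc1ccc(OC)cc1)CC#CC(=O)CO[Si](C)(C)C(C)(C)C | intermediate
11 | allyl alcohol | C=CCO | starting material
12 | (R,E)-4-(allyloxy)-1-(tert-butyldimethylsilyloxy)-6-(4-methoxybenzyloxy)-8-methylnona-3,8-dien-2-one | C=C(C)C[C@@H](OCc1ccc(OC)cc1)C/C(OCC=C)=C\C(=O)CO[Si](C)(C)C(C)(C)C | intermediate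
13 | (E)-1-(tert-butyldimethylsilyloxy)-3-[(4R,6Z)-4-(4-methoxybenzyloxy)-6-methyl-3,4,5,8-tetrahydro-2H-oxocin-2-ylidene]propan-2-one | O=C(CO[Si](C)(C)C(C)(C)C)/C=C1\C[C@H](OCc2ccc(OC)cc2)C/C(C)=C\CO1 | intermediate
14 | (2E,4R,6Z)-2-[2-(tert-butyldimethylsilyloxymethyl)prop-2-en-1-ylidene]-4-(4-methoxybenzyloxy)-6-methyl-3,4,5,8-tetrahydro-2H-oxocine | C=C(CO[Si](C)(C)C(C)(C)C)/C=C1\C[C@H](OCc2ccc(OC)cc2)C/C(C)=C\CO1 | intermediate
15 | (2R,3S,5R)-2-[3-(tert-butyldimethylsilyloxy)prop-1-en-2-yl]-5-(4-methoxybenzyloxy)-3-methyl-3-vinylcyclohexan-1-one | C=C[C@]1(C)C[C@@H](OCc2ccc(OC)cc2)CC(=O)[C@H]1C(=C)CO[Si](C)(C)C(C)(C)C | intermediate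
16 | diethyl 2-oxomalonate | CCOC(=O)C(=O)C(=O)OCC | starting material
17 | diethyl 2-hydroxy-2-[(3R,4S,6R)-3-[3-(tert-butyldimethylsilyloxy)prop-1-en-2-yl]-6-(4-methoxybenzyloxy)-4-methyl-2-oxo-4-vinylcyclohexyl]malonate (ring C4 epimers) | C=C[C@]1(C)C[C@@H](OCc2ccc(OC)cc2)C(C(O)(C(=O)OCC)C(=O)OCC)C(=O)[C@H]1C(=C)CO[Si](C)(C)C(C)(C)C | intermediate
18 | diethyl 2-[(3R,4S,6R)-3-[3-(tert-butyldimethylsilyloxy)prop-1-en-2-yl]-6-(4-methoxybenzyloxy)-4-methyl-2-oxo-4-vinylcyclohexylidene]malonate | C=C[C@]1(C)C[C@@H](OCc2ccc(OC)cc2)C(=C(C(=O)OCC)C(=O)OCC)C(=O)[C@H]1C(=C)CO[Si](C)(C)C(C)(C)C | intermediate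
19 | diethyl 2-[(1R,3R,4S,6R)-3-[3-(tert-butyldimethylsilyloxy)prop-1-en-2-yl]-6-(4-methoxybenzyloxy)-4-methyl-2-oxo-4-vinylcyclohexyl]malonate | C=C[C@]1(C)C[C@@H](OCc2ccc(OC)cc2)[C@@H](C(C(=O)OCC)C(=O)OCC)C(=O)[C@H]1C(=C)CO[Si](C)(C)C(C)(C)C | intermediate
20 | diethyl 2-[(1S,2S,3R,4S,6R)-3-[3-(tert-butyldimethylsilyloxy)prop-1-en-2-yl]-2-hydroxy-6-(4-methoxybenzyloxy)-4-methyl-4-vinylcyclohexyl]malonate | C=C[C@]1(C)C[C@@H](OCc2ccc(OC)cc2)[C@@H](C(C(=O)OCC)C(=O)OCC)[C@@H](O)[C@H]1C(=C)CO[Si](C)(C)C(C)(C)C | intermediate
21 | O5-triethylsilyl ether of 20 | C=C[C@]1(C)C[C@@H](OCc2ccc(OC)cc2)[C@@H](C(C(=O)OCC)C(=O)OCC)[C@@H](O[Si](CC)(CC)CC)[C@H]1C(=C)CO[Si](C)(C)C(C)(C)C | intermediate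
22 | malonic acid from 21 (both ethyl esters hydrolysed) | C=C[C@]1(C)C[C@@H](OCc2ccc(OC)cc2)[C@@H](C(C(=O)O)C(=O)O)[C@@H](O[Si](CC)(CC)CC)[C@H]1C(=C)CO[Si](C)(C)C(C)(C)C | intermediate
23 | 2-substituted acrylic acid (O5-TES, O3-PMB, primary O-TBS) | C=C[C@]1(C)C[C@@H](OCc2ccc(OC)cc2)[C@@H](C(=C)C(=O)O)[C@@H](O[Si](CC)(CC)CC)[C@H]1C(=C)CO[Si](C)(C)C(C)(C)C | intermediate
24 | 2-(trimethylsilyl)ethyl ester of 23 | C=C[C@]1(C)C[C@@H](OCc2ccc(OC)cc2)[C@@H](C(=C)C(=O)OCC[Si](C)(C)C)[C@@H](O[Si](CC)(CC)CC)[C@H]1C(=C)CO[Si](C)(C)C(C)(C)C | intermediate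
25 | C3 alcohol from 24 (PMB removed) | C=C[C@]1(C)C[C@@H](O)[C@@H](C(=C)C(=O)OCC[Si](C)(C)C)[C@@H](O[Si](CC)(CC)CC)[C@H]1C(=C)CO[Si](C)(C)C(C)(C)C | intermediate
26 | methyl (S)-3-hydroxy-2-methylpropanoate | COC(=O)[C@@H](C)CO | starting material
27 | methyl (S)-3-(tert-butyldimethylsilyloxy)-2-methylpropanoate | COC(=O)[C@@H](C)CO[Si](C)(C)C(C)(C)C | intermediate
28 | (S)-3-(tert-butyldimethylsilyloxy)-2-methylpropanoic acid | OC(=O)[C@@H](C)CO[Si](C)(C)C(C)(C)C | intermediate
29 | (S)-3-(tert-butyldimethylsilyloxy)-2-methylpropanoic 2,4,6-trichlorobenzoic anhydride | O=C(OC(=O)c1c(Cl)cc(Cl)cc1Cl)[C@@H](C)CO[Si](C)(C)C(C)(C)C | intermediate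
30 | fully protected ester (O3 acyl from 28, O5-TES, two primary O-TBS, 2-(trimethylsilyl)ethyl acrylate) | C=C[C@]1(C)C[C@@H](OC(=O)[C@@H](C)CO[Si](C)(C)C(C)(C)C)[C@@H](C(=C)C(=O)OCC[Si](C)(C)C)[C@@H](O[Si](CC)(CC)CC)[C@H]1C(=C)CO[Si](C)(C)C(C)(C)C | intermediate
31 | 2-[(1S,2S,3R,4S,6R)-4-ethenyl-2-hydroxy-6-[(2S)-3-hydroxy-2-methylpropanoyl]oxy-3-(3-hydroxyprop-1-en-2-yl)-4-methylcyclohexyl]prop-2-enoic acid | C=C[C@]1(C)C[C@@H](OC(=O)[C@@H](C)CO)[C@@H](C(=C)C(=O)O)[C@@H](O)[C@H]1C(=C)CO | target

## Step count and risks

Total step count: 20. Longest linear sequence: 18 steps (steps 1 to 16, then 19 and 20).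

**Step 9 (ring contraction).** The all-chair preference may erode at 150 °C (a boat-like pericyclic array would invert C6), and the cis-dienyl ether may drift thermally ([1,5]-hydrogen shift, adventitious hydrolysis) before the sigmatropic shift. The fallback sets out from 14 and comes back at 15. Compound 14 is treated with iBu3Al in toluene from −78 °C to rt; this aluminium-promoted reductive Claisen rearrangement runs far below the thermal window and should deliver the ring-contracted cyclohexanol F1 (C5 carbinol as an epimer mixture, formed by hydride transfer from the isobutyl group to the rearranged ketone). Oxidation of the cyclohexanol F1 with Dess–Martin periodinane in CH2Cl2 then gives 15.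

**Step 19 (esterification of the C3 hydroxyl).** Acyl transfer to the hindered axial C3 hydroxyl may be so slow that translactonisation of this hydroxyl onto the neighbouring acrylate ester and epimerisation of the activated acid take over. The fallback sets out from 25 (and 26) and comes back at 31. Ester 26 is saponified (LiOH, THF–H2O) to (S)-3-hydroxy-2-methylpropanoic acid F4, which is closed with benzenesulfonyl chloride in pyridine at 0 °C to (S)-3-methyloxetan-2-one F5. This small, strain-activated acyl donor has no α-activation and should acylate 25 by acyl–oxygen opening (DMAP, CH2Cl2, rt) to the hydroxy ester F6 with its side-chain hydroxyl already free. The hydroxy ester F6 is deprotected under the conditions of step 20 to give 31.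

**Step 11 (dehydration to the alkylidene malonate).** Retro-aldol loss of the ketomalonate or substitution by chloride may outrun β-elimination toward the congested tetrasubstituted olefin. The fallback sets out from 15 and comes back at 19, reversing the polarity at C4. Ketone 15 is converted (LiN(iPr)2, Me3SiCl, THF, −78 °C) into the kinetic silyl enol ether F2, which N-bromosuccinimide brominates from the face opposite to O3, the C1 methyl and the C6 side chain to give the α-bromo ketone F3. SN2 displacement of the α-bromo ketone F3 with NaCH(CO2Et)2 in THF–DMF at 0 °C, with inversion, should give keto malonate 19 with the malonyl group cis to O3. Compound 19 is then reduced as in step 12.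

## Further compounds

F1 | step 9 | (2R,3S,5R)-2-[3-(tert-butyldimethylsilyloxy)prop-1-en-2-yl]-5-(4-methoxybenzyloxy)-3-methyl-3-vinylcyclohexan-1-ol (C1 epimers) | C=C[C@]1(C)C[C@@H](OCc2ccc(OC)cc2)CC(O)[C@H]1C(=C)CO[Si](C)(C)C(C)(C)C
F2 | step 11 | trimethylsilyl enol ether of 15 toward C4 | C=C[C@]1(C)C[C@@H](OCc2ccc(OC)cc2)C=C(O[Si](C)(C)C)[C@H]1C(=C)CO[Si](C)(C)C(C)(C)C
F3 | step 11 | C4 bromo ketone from 15 (bromine trans to the C3 oxygen) | C=C[C@]1(C)C[C@@H](OCc2ccc(OC)cc2)[C@H](Br)C(=O)[C@H]1C(=C)CO[Si](C)(C)C(C)(C)C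
F4 | step 19 | (S)-3-hydroxy-2-methylpropanoic acid | OC(=O)[C@@H](C)CO
F5 | step 19 | (S)-3-methyloxetan-2-one | O=C1OC[C@@H]1C
F6 | step 19 | O3 (S)-3-hydroxy-2-methylpropanoate of 25 (side-chain hydroxyl free) | C=C[C@]1(C)C[C@@H](OC(=O)[C@@H](C)CO)[C@@H](C(=C)C(=O)OCC[Si](C)(C)C)[C@@H](O[Si](CC)(CC)CC)[C@H]1C(=C)CO[Si](C)(C)C(C)(C)C
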